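The route cuts ring C of the flavanonol at two bonds, O1–C8a and C2–C3. The feature exploited is that C4=O makes C3 enolisable and at the same time activates C8a of ring A, which lies ortho to the acyl group, towards nucleophilic aromatic substitution. In one flask a catalytic enantioselective anti-selective Mukaiyama aldol addition joins a ring A (Z)-α-methoxy enol silane carrying fluorine at the future C8a to the benzyl-protected ring B aldehyde, setting C2 and C3, and fluoride then lets the aldolate oxygen displace the aryl fluoride to close the pyranone. Hydrogenolysis of three benzyl ethers finishes the synthesis.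

Key step: step 7

Remark: flavonoid numbering is used (O1, C2, C3, C4, C4a, C5 to C8, C8a; primed numbers for ring B), the target is the 2,3-trans (2R,3R) isomer, and 5-fluoro-1,2,3-trimethoxybenzene is taken to be a catalogue compound.

Step 1
Reactants: 1 5-fluoro-1,2,3-trimethoxybenzene; 2 N,2-dimethoxy-N-methylacetamide
Product: 5 1-(6-fluoro-2,3,4-trimethoxyphenyl)-2-methoxyethan-1-one, via aryllithium 3 (not isolated), via lithium hemiaminal adduct 4 (not isolated)
Conditions: n-BuLi (1.05 equiv), THF, −78 °C; then 2, −78 → −20 °C; then H2O
Reagents that add atoms: n-butyllithium [Li]CCCC (its lithium is held only in intermediates 3 and 4)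
Why: Directed ortho-metalation followed by acylation of the aryllithium with an N-methoxy-N-methylamide should work because the only ring C–H type of 1 is flanked by fluorine and methoxy, the aryllithium is kept at −78 °C so that LiF is not lost, and the chelated tetrahedral adduct 4 prevents a second addition.

Step 2
Reactants: 5 1-(6-fluoro-2,3,4-trimethoxyphenyl)-2-methoxyethan-1-one
Product: 7 1-(6-fluoro-2-hydroxy-3,4-dimethoxyphenyl)-2-methoxyethan-1-one, via aryloxydichloroborane 6 (not isolated)
Conditions: BCl3 (1.2 equiv), CH2Cl2, −78 → 0 °C; then H2O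
Reagents that add atoms: boron trichloride ClB(Cl)Cl (boron and chlorine are held only in intermediate 6)
Why: Chelation-controlled O-demethylation should be selective because BCl3 bound to the ketone oxygen forms a six-membered chelate only with the ortho methoxy oxygen, so chloride removes that methyl group while the other aryl methyl ethers and the aliphatic α-methoxy group remain.

Step 3
Reactants: 7 1-(6-fluoro-2-hydroxy-3,4-dimethoxyphenyl)-2-methoxyethan-1-one
Product: 8 1-[2-(benzyloxy)-6-fluoro-3,4-dimethoxyphenyl]-2-methoxyethan-1-one
Conditions: BnBr (1.2 equiv), K2CO3, DMF, 50 °C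
Reagents that add atoms: benzyl bromide BrCc1ccccc1
Why: Williamson etherification of the phenol should be clean because carbonate is too weak a base to enolise the ketone or to provoke substitution of the aryl fluoride.

Step 4
Reactants: 8 1-[2-(benzyloxy)-6-fluoro-3,4-dimethoxyphenyl]-2-methoxyethan-1-one
Product: 9 tert-butyl{[(Z)-1-[2-(benzyloxy)-6-fluoro-3,4-dimethoxyphenyl]-2-methoxyethenyl]oxy}dimethylsilane
Conditions: TBSOTf (1.3 equiv), Et3N (2 equiv), CH2Cl2, 0 °C
Reagents that add atoms: tert-butyldimethylsilyl trifluoromethanesulfonate CC(C)(C)[Si](C)(C)OS(=O)(=O)C(F)(F)F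
Why: Soft enolisation with O-silylation of the α-methoxy ketone is expected to give mainly the (Z)-enol silane, in which the methoxy group lies trans to the bulky 2,6-disubstituted aryl group, and the geometry is not critical for the open transition state of step 7.

Step 5
Reactants: 10 2-methoxybenzene-1,4-diol
Product: 11 1,4-bis(benzyloxy)-2-methoxybenzene
Conditions: BnBr (2.3 equiv), K2CO3, DMF, 60 °C, under N2
Reagents that add atoms: benzyl bromide BrCc1ccccc1
Why: Double Williamson etherification should proceed cleanly when air is excluded so that the hydroquinone is not oxidised to the quinone before it is alkylated.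

Step 6
Reactants: 11 1,4-bis(benzyloxy)-2-methoxybenzene
Product: 13 2,5-bis(benzyloxy)-4-methoxybenzaldehyde, via iminium chloride 12 (not isolated)
Conditions: POCl3 (1.5 equiv), DMF, 0 → 70 °C; then H2O
Reagents that add atoms: N,N-dimethylformamide CN(C)C=O; water O; phosphoryl chloride O=P(Cl)(Cl)Cl (its chloride is held only in intermediate 12)
Why: Vilsmeier–Haack formylation should occur at the position para to the methoxy group and ortho to a benzyloxy group, the most activated and least hindered site as in the formylation of 1,2,4-trialkoxybenzenes, and water then hydrolyses the iminium salt.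

Step 7
Reactants: 9 tert-butyl{[(Z)-1-[2-(benzyloxy)-6-fluoro-3,4-dimethoxyphenyl]-2-methoxyethenyl]oxy}dimethylsilane; 13 2,5-bis(benzyloxy)-4-methoxybenzaldehyde
Product: 15 (2R,3R)-5-(benzyloxy)-2-[2,5-bis(benzyloxy)-4-methoxyphenyl]-3,6,7-trimethoxychroman-4-one, via trichlorosilyl aldolate 14 (not isolated)
Conditions: SiCl4 (1.2 equiv), (S,S)-bisphosphoramide (5 mol %; two cyclic phosphoramide units derived from N,N'-dimethyl-1,1'-binaphthyl-2,2'-diamine, joined by an N,N'-dimethylpentane-1,5-diamine linker), iPr2NEt (10 mol %), CH2Cl2, −78 °C; then DMF, CsF (8 equiv), −78 → 0 °C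
Reagents that add atoms: silicon tetrachloride Cl[Si](Cl)(Cl)Cl (its SiCl3 group is held only in intermediate 14)
Why: The step is a Lewis-base-catalysed, SiCl4-mediated Mukaiyama aldol addition followed in the same flask by fluoride-triggered intramolecular SNAr: the phosphoramide-bound trichlorosilyl cation activates aldehyde 13, enol silane 9 adds through an open antiperiplanar transition state to form the C2–C3 bond, and chloride takes the TBS group to leave aldolate 14. The catalyst controls C2 by exposing only the Si face of the aldehyde (the (S,S)-antipode is specified on the expectation that the (R,R)-form of this catalyst family directs nucleophiles to the Re face of aryl aldehydes), and C3 is set relative to C2 by the anti preference of the open transition state for an α-methoxy enol silane that carries a bulky 2,6-disubstituted aryl group. CsF in DMF then strips the chlorides from silicon and frees the aldolate oxygen as a caesium alkoxide or fluorosilicate, which attacks the fluorine-bearing carbon C8a ortho to the ketone and expels fluoride through an anionic σ-adduct stabilised by the C4 carbonyl. Ring C therefore closes by a polar six-membered addition–elimination at an sp2 carbon with retention at C2 and C3, so anti-14 gives the 2,3-trans chromanone 15. The step needs ring closure to outrun retro-aldol cleavage and β-elimination and to occur at C–F and not at the benzyloxy-bearing carbon; the ortho-acyl activation, the superior nucleofugality of fluoride, the two meta oxygen substituents, the para methoxy group twisted out of conjugation by its two neighbours, the benzyl ether that prevents a deactivating phenoxide and the low temperature should secure this. The closest known reaction types are the catalytic enantioselective anti-aldol addition of α-alkoxy enol silanes to aryl aldehydes and the alkoxide–fluoroarene SNAr closure of chroman rings.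

Step 8
Reactants: 15 (2R,3R)-5-(benzyloxy)-2-[2,5-bis(benzyloxy)-4-methoxyphenyl]-3,6,7-trimethoxychroman-4-one
Product: 16 (2R,3R)-2-(2,5-dihydroxy-4-methoxyphenyl)-5-hydroxy-3,6,7-trimethoxychroman-4-one
Conditions: H2 (1 atm), 10% Pd/C, EtOAc, rt; work-up under argon
Reagents that add atoms: none
Why: Hydrogenolysis of the three aryl benzyl ethers is neutral, so C3 is not enolised and ring C is not opened, the cyclic C2–O1 benzylic ether should cleave much more slowly than the O-benzyl groups, and exclusion of air protects the ring B hydroquinone.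

Compound list
1 | 5-fluoro-1,2,3-trimethoxybenzene | COc1cc(F)cc(OC)c1OC | starting material
2 | N,2-dimethoxy-N-methylacetamide | COCC(=O)N(C)OC | starting material
3 | (6-fluoro-2,3,4-trimethoxyphenyl)lithium (not isolated) | [Li]c1c(F)cc(OC)c(OC)c1OC | intermediate
4 | lithium 1-(6-fluoro-2,3,4-trimethoxyphenyl)-2-methoxy-1-[methoxy(methyl)amino]ethan-1-olate (not isolated) | COCC(O[Li])(N(C)OC)c1c(F)cc(OC)c(OC)c1OC | intermediate
5 | 1-(6-fluoro-2,3,4-trimethoxyphenyl)-2-methoxyethan-1-one | COCC(=O)c1c(F)cc(OC)c(OC)c1OC | intermediate
6 | dichloro[3-fluoro-5,6-dimethoxy-2-(methoxyacetyl)phenoxy]borane (not isolated) | COCC(=O)c1c(F)cc(OC)c(OC)c1OB(Cl)Cl | intermediate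
7 | 1-(6-fluoro-2-hydroxy-3,4-dimethoxyphenyl)-2-methoxyethan-1-one | COCC(=O)c1c(F)cc(OC)c(OC)c1O | intermediate
8 | 1-[2-(benzyloxy)-6-fluoro-3,4-dimethoxyphenyl]-2-methoxyethan-1-one | COCC(=O)c1c(F)cc(OC)c(OC)c1OCc1ccccc1 | intermediate
9 | tert-butyl{[(Z)-1-[2-(benzyloxy)-6-fluoro-3,4-dimethoxyphenyl]-2-methoxyethenyl]oxy}dimethylsilane | CO/C=C(\O[Si](C)(C)C(C)(C)C)c1c(F)cc(OC)c(OC)c1OCc1ccccc1 | intermediate
10 | 2-methoxybenzene-1,4-diol | COc1cc(O)ccc1O | starting material
11 | 1,4-bis(benzyloxy)-2-methoxybenzene | COc1cc(OCc2ccccc2)ccc1OCc1ccccc1 | intermediate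
12 | N-[2,5-bis(benzyloxy)-4-methoxybenzylidene]-N-methylmethanaminium chloride (not isolated) | COc1cc(OCc2ccccc2)c(C=[N+](C)C)cc1OCc1ccccc1.[Cl-] | intermediate
13 | 2,5-bis(benzyloxy)-4-methoxybenzaldehyde | COc1cc(OCc2ccccc2)c(C=O)cc1OCc1ccccc1 | intermediate
14 | (2R,3R)-1-[2-(benzyloxy)-6-fluoro-3,4-dimethoxyphenyl]-3-[2,5-bis(benzyloxy)-4-methoxyphenyl]-2-methoxy-3-[(trichlorosilyl)oxy]propan-1-one, the anti aldolate (not isolated) | COc1cc(OCc2ccccc2)c([C@@H](O[Si](Cl)(Cl)Cl)[C@@H](OC)C(=O)c2c(F)cc(OC)c(OC)c2OCc2ccccc2)cc1OCc1ccccc1 | intermediate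
15 | (2R,3R)-5-(benzyloxy)-2-[2,5-bis(benzyloxy)-4-methoxyphenyl]-3,6,7-trimethoxychroman-4-one (2,3-trans) | COc1cc(OCc2ccccc2)c([C@H]2Oc3cc(OC)c(OC)c(OCc4ccccc4)c3C(=O)[C@@H]2OC)cc1OCc1ccccc1 | intermediate
16 | (2R,3R)-2-(2,5-dihydroxy-4-methoxyphenyl)-5-hydroxy-3,6,7-trimethoxychroman-4-one (2,3-trans) | COc1cc(O)c([C@H]2Oc3cc(OC)c(OC)c(O)c3C(=O)[C@@H]2OC)cc1O | target

Total step count: 8. Longest linear sequence: 6 steps (steps 1, 2, 3, 4, 7 and 8); steps 5 and 6 form the second branch.

Steps most likely to fail

Step 7. The enantiomeric purity set in the aldol stage may erode through retro-aldol cleavage of the freed aldolate before ring closure; β-elimination or sluggish cyclisation at low temperature may also intervene. Fallback: stereocontrol is moved from the catalyst to a resolution, still forming both bonds in one flask. Setting out from ketone 8 and aldehyde 13, the potassium enolate of 8 (KN(SiMe3)2, THF, −78 °C) is treated with 13 and warmed to 0 °C. The reversible aldol addition is then drained by the irreversible intramolecular SNAr, and base equilibrates C3 to the diequatorial arrangement. This should give racemic 2,3-trans-5-(benzyloxy)-2-[2,5-bis(benzyloxy)-4-methoxyphenyl]-3,6,7-trimethoxychroman-4-one F1. Preparative chromatography on a chiral stationary phase (amylose tris(3,5-dimethylphenylcarbamate)) separates the enantiomers, and the (2R,3R)-form is 15, where the route is rejoined before step 8.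

Step 8. Hydrogenolytic opening of ring C at the benzylic C2–O1 bond, or reduction of the C4 ketone, may compete with removal of the benzyl groups. Fallback: non-reductive debenzylation of 15 with BCl3 and pentamethylbenzene as cation scavenger (CH2Cl2, −78 °C). At that temperature the methyl ethers should be untouched, and 16 is reached directly with no new compound on the way.

Step 2. Chemoselectivity may be lost through cleavage of the aliphatic α-methoxy group or of a second aryl methyl ether once boron is chelated by the α-alkoxy ketone. Fallback: the demethylation is done before the α-methoxy ketone exists. Setting out from 1, aryllithium 3 is formed as in step 1 and quenched with DMF to give 6-fluoro-2,3,4-trimethoxybenzaldehyde F2. BCl3 (CH2Cl2, −78 → 0 °C) then removes only the methyl group ortho to the formyl group to give 6-fluoro-2-hydroxy-3,4-dimethoxybenzaldehyde F3. Benzylation (BnBr, K2CO3, DMF) gives 2-(benzyloxy)-6-fluoro-3,4-dimethoxybenzaldehyde F4. Addition of methoxymethyllithium (from Bu3SnCH2OMe and n-BuLi, THF, −78 °C) gives racemic 1-[2-(benzyloxy)-6-fluoro-3,4-dimethoxyphenyl]-2-methoxyethan-1-ol F5, and oxidation (DMP, CH2Cl2, rt) returns to the route at 8.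

Further compounds
F1 | step 7 | racemic 2,3-trans-5-(benzyloxy)-2-[2,5-bis(benzyloxy)-4-methoxyphenyl]-3,6,7-trimethoxychroman-4-one (equal amounts of the (2R,3R) and (2S,3S) forms) | COc1cc(OCc2ccccc2)c([C@H]2Oc3cc(OC)c(OC)c(OCc4ccccc4)c3C(=O)[C@@H]2OC)cc1OCc1ccccc1.COc1cc(OCc2ccccc2)c([C@@H]2Oc3cc(OC)c(OC)c(OCc4ccccc4)c3C(=O)[C@H]2OC)cc1OCc1ccccc1
F2 | step 2 | 6-fluoro-2,3,4-trimethoxybenzaldehyde | COc1cc(F)c(C=O)c(OC)c1OC
F3 | step 2 | 6-fluoro-2-hydroxy-3,4-dimethoxybenzaldehyde | COc1cc(F)c(C=O)c(O)c1OC
F4 | step 2 | 2-(benzyloxy)-6-fluoro-3,4-dimethoxybenzaldehyde | COc1cc(F)c(C=O)c(OCc2ccccc2)c1OC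
F5 | step 2 | racemic 1-[2-(benzyloxy)-6-fluoro-3,4-dimethoxyphenyl]-2-methoxyethan-1-ol | COCC(O)c1c(F)cc(OC)c(OC)c1OCc1ccccc1
F0 | step 8 | none | none
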